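**Plan**

1. Locants used below (iridal convention): C1 = CHO, C2 = its α-carbon, C3–C5 = hydroxypropyl chain (C3 = CH2OH); ring B = C6 (CH), C7 (alkylidene carbon), C8, C9, C10 (C(CH3)OH), C11 (spiro); ring S = C11, C12, C13, C14 (CH), C26 (CHOH); side chain C15 (=CH2) to C19; C28 = CH2OAc.
2. Cuts, last to first: C15–C16 (Stille), C14–C15 (acetyl cation equivalent on the C26 enol ether), C10–CH3 (organocerium), C6–C11 (closure of ring B), C10–C11 (enamine acylation), C4–C5 and C4–C6 (cyclopropanation), C6–C7 (Stille on an enol triflate).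
3. Enabling feature: C6 is both allylic to the exocyclic C7=C2 alkene and γ to the oxidised chain end C3, so C5 and C4 can be folded back onto C6 as a cyclopropane whose C4 bears two esters (one is C3, the other an activating group lost as CO2). C11 lies between the oxygenated carbons C26 and C10, so it is the central carbon of a 1,3-diketone.
4. Forward order: acyclic Z tetrasubstituted enoate, then vinylcyclopropane diester, then 2-acylcyclopentanone (ring S bought as a cyclopentanone enamine), then strain-release spirocyclisation that forms ring B and spiro C11, then C10 carbinol, C14 substituent and C26 carbinol, then the triene by cross-coupling, then unmasking.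
5. Stereochemistry: C6 from an asymmetric cyclopropanation (inverted in the ring opening); C11 from the chelated chair transition state of the ring closure; C10, C14 and C26 from the spirocycle (equatorial methyl addition, attack on the ring S face away from the C10 methyl, C10-hydroxyl-directed hydride). C2=C7 comes from a chelation-controlled Z enol triflate, C18=C19 from a Still–Gennari olefination, C16=C17 from an E stannane.
6. Helpers removed later: second malonate ester (as CO2), C10 ketone (to the carbinol), dioxolane (to methyl ketone, then alkenyl triflate), silyl ethers.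

Key step: step 7

Remark: 2-methoxy-2-methyl-1,3-dioxolane (step 10) is taken as an available orthoester; it is otherwise the exchange product of trimethyl orthoacetate and ethane-1,2-diol.

**Route**

Step 1
Reactants: 1 dimethyl 3-oxohexanedioate
Product: 2 dimethyl 2-methyl-3-oxohexanedioate
Conditions: K2CO3, MeI, acetone, 25 °C
Reagents that add atoms: iodomethane, CI
Why: Carbonate deprotonates only the doubly activated C2–H and the β-keto ester enolate is C-methylated (acetoacetic ester alkylation); the new centre is labile and of no consequence.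

Step 2
Reactants: 2 dimethyl 2-methyl-3-oxohexanedioate
Product: 3 dimethyl (2Z)-2-methyl-3-(trifluoromethanesulfonyloxy)hex-2-enedioate
Conditions: Tf2O, aq. LiOH, toluene, 5 °C
Reagents that add atoms: trifluoromethanesulfonic anhydride, O=S(=O)(OS(=O)(=O)C(F)(F)F)C(F)(F)F
Why: The lithium-chelated Z enolate of the β-keto ester is trapped on oxygen (chelation-controlled enol triflate formation), which fixes the C2=C7 geometry with the ester cis to the future C6.

Step 3
Reactants: 3 dimethyl (2Z)-2-methyl-3-(trifluoromethanesulfonyloxy)hex-2-enedioate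
Product: 4 dimethyl (2Z)-3-ethenyl-2-methylhex-2-enedioate
Conditions: CH2=CHSnBu3, Pd(PPh3)4 (cat.), LiCl, THF, 60 °C
Reagents that add atoms: tributyl(ethenyl)stannane, C=C[Sn](CCCC)(CCCC)CCCC
Why: Stille coupling of the activated β-triflyloxy enoate proceeds with retention of alkene geometry and brings in C6 and C5.

Step 4
Reactants: 4 dimethyl (2Z)-3-ethenyl-2-methylhex-2-enedioate; 5 di-tert-butyl 2-diazopropanedioate
Product: 6 di-tert-butyl (2S)-2-[(2Z)-1,6-dimethoxy-2-methyl-1,6-dioxohex-2-en-3-yl]cyclopropane-1,1-dicarboxylate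
Conditions: Cu(MeCN)4PF6 (5 mol%), chiral side-arm bis(oxazoline) ligand (6 mol%), CH2Cl2, 25 °C, slow addition of 5
Reagents that add atoms: none
Why: A chiral monovalent copper carbene (bis(oxazoline)-controlled asymmetric cyclopropanation) adds to the terminal, least hindered alkene of the diene and sets C6 as S, the ligand antipode being chosen for this sense; the tetrasubstituted enoate alkene is inert.

Step 5
Reactants: 6 di-tert-butyl (2S)-2-[(2Z)-1,6-dimethoxy-2-methyl-1,6-dioxohex-2-en-3-yl]cyclopropane-1,1-dicarboxylate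
Product: 7 (4Z)-4-[(1S)-2,2-bis(tert-butoxycarbonyl)cyclopropyl]-6-methoxy-5-methyl-6-oxohex-4-enoic acid
Conditions: LiOH (1.1 equiv), THF/H2O, 0 °C; then aq. HCl to pH 3
Reagents that add atoms: lithium hydroxide, [Li+].[OH-]
Why: Saponification takes only the unhindered saturated methyl ester; the tert-butyl esters and the tetrasubstituted conjugated ester are spared.

Step 6
Reactants: 7 (4Z)-4-[(1S)-2,2-bis(tert-butoxycarbonyl)cyclopropyl]-6-methoxy-5-methyl-6-oxohex-4-enoic acid; 8 1-(cyclopent-1-en-1-yl)pyrrolidine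
Product: 11 di-tert-butyl (2S)-2-[(2Z)-1-methoxy-2-methyl-1,6-dioxo-6-(2-oxocyclopentyl)hex-2-en-3-yl]cyclopropane-1,1-dicarboxylate, via acid chloride 9 (not isolated), via acyl enamine 10 (not isolated)
Conditions: 1-chloro-N,N,2-trimethylprop-1-en-1-amine, CH2Cl2, 0 °C; then 8, Et3N, 0 → 25 °C; then 1 M aq. HCl, 25 °C
Reagents that add atoms: water, O
Why: Stork enamine acylation: the neutral chloroenamine gives the acid chloride without acid, the enamine is C-acylated and aqueous acid hydrolyses the acyl enamine to the 2-acylcyclopentanone, whose ring stereocentre is labile and of no consequence.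

Step 7
Reactants: 11 di-tert-butyl (2S)-2-[(2Z)-1-methoxy-2-methyl-1,6-dioxo-6-(2-oxocyclopentyl)hex-2-en-3-yl]cyclopropane-1,1-dicarboxylate
Product: 12 spiro diketone malonate (6R,11S)
Conditions: Mg(OTf)2 (0.3 equiv), i-Pr2NEt (0.3 equiv), ClCH2CH2Cl, 60 °C
Reagents that add atoms: none
Why: Soft enolisation gives the magnesium-chelated, U-shaped enolate of the 2-acylcyclopentanone, whose central carbon C11 attacks the cyclopropane carbon C6 in an SN2 sense anti to the C6–C4 bond; release of ring strain and departure of a malonate anion (protonated by unreacted diketone, so base is catalytic) drive the reaction. The closest known reaction type is the intramolecular homoconjugate (spiro-mode) addition of 1,3-dicarbonyl carbanions to cyclopropane-1,1-diesters. Ring B closes in the 6-exo-tet mode, the breaking C6–C4 bond lying outside the new ring. C6 is set by inversion of the S cyclopropane centre; C11 is set relative to C6 in a chair-like transition state in which allylic 1,3-strain with the ester on C2 forces the C5 arm axial and the chelated enolate places C26 equatorial, that is cis to this arm. The step needs C- over O-alkylation and attack at C6 rather than at C5 or the alkene: divalent magnesium ties up both oxygens, C6 is the only carbon that is both allylic (γ to the C1 ester) and activated by the geminal diester, attack at C5 would need a seven-membered ring, and the electron-poor alkene disfavours ionisation so that the configuration at C6 is not lost.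

Step 8
Reactants: 12 spiro diketone malonate (6R,11S)
Product: 14 spiro diketone acid (6R,11S), via malonic acid 13 (not isolated)
Conditions: CF3CO2H, CH2Cl2, 0 → 25 °C; then dioxane, 100 °C
Reagents that add atoms: none
Why: Acidolysis removes both tert-butyl groups and the malonic acid loses CO2 on warming (malonic acid decarboxylation), which takes out the second activating ester and leaves C3 as a carboxylic acid without any base that could cleave the 1,3-diketone.

Step 9
Reactants: 14 spiro diketone acid (6R,11S)
Product: 15 hydroxy ketone acid (6R,10S,11R)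
Conditions: CeCl3, MeLi (2.5 equiv), THF, −78 °C
Reagents that add atoms: methyllithium, [Li]C
Why: The weakly basic organocerium reagent (1,2-addition) attacks the six-ring ketone, which is more electrophilic than the five-ring one, from the equatorial side because the axial face is blocked by the axial C5 arm on C6; this gives the axial C10 hydroxyl cis to C26 and to the C6 arm, one equivalent being consumed by the acid.

Step 10
Reactants: 15 hydroxy ketone acid (6R,10S,11R)
Product: 17 ketal hydroxy ketone acid (6R,10S,11R,14R), via silyl enol ether 16 (not isolated)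
Conditions: Me3SiOTf, Et3N, CH2Cl2, 0 °C; then 2-methoxy-2-methyl-1,3-dioxolane, Me3SiOTf (cat.), −78 → −40 °C; citric acid, MeOH work-up
Reagents that add atoms: 2-methoxy-2-methyl-1,3-dioxolane, COC1(C)OCCO1
Why: Mukaiyama-type alkylation of the only possible silyl enol ether (C26 towards C14) by the 2-methyl-1,3-dioxolan-2-ylium ion installs the masked acetyl group on the face of ring S that looks towards C6, the other face being screened by the equatorial methyl on C10 (the epimerisable centre can also settle there); the silyl ester and tertiary silyl ether fall off on mild acidic work-up.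

Step 11
Reactants: 17 ketal hydroxy ketone acid (6R,10S,11R,14R)
Product: 18 ketal diol acid (6R,10S,11S,14R,26R)
Conditions: Me4NBH(OAc)3, MeCN/AcOH, −20 °C
Reagents that add atoms: none
Why: Hydroxyl-directed reduction (Evans–Saksena type): the borohydride bound to the C10 oxygen delivers hydride to C26 from the C10 side, which is also the side away from the C14 substituent, so the new hydroxyl is cis to C6 and to the C14 substituent.

Step 12
Reactants: 18 ketal diol acid (6R,10S,11S,14R,26R)
Product: 19 ketal tetraol (6R,10S,11S,14R,26R)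
Conditions: LiAlH4, THF, 0 → 40 °C
Reagents that add atoms: none
Why: LiAlH4 reduces the carboxylic acid to the C3 carbinol and the hindered conjugated ester to the C1 allylic alcohol (1,2-reduction) without touching the ketal or the alkene.

Step 13
Reactants: 19 ketal tetraol (6R,10S,11S,14R,26R)
Product: 20 ketal tetrakis(silyl ether) (6R,10S,11S,14R,26R)
Conditions: t-BuMe2SiOTf (6 equiv), 2,6-lutidine, CH2Cl2, −78 → 25 °C
Reagents that add atoms: tert-butyldimethylsilyl trifluoromethanesulfonate, CC(C)(C)[Si](C)(C)OS(=O)(=O)C(F)(F)F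
Why: Exhaustive silylation with the silyl triflate covers the two primary, the secondary and the tertiary hydroxyl so that no acidic proton interferes with the later enolate and coupling steps; the ketone ketal tolerates the conditions.

Step 14
Reactants: 20 ketal tetrakis(silyl ether) (6R,10S,11S,14R,26R)
Product: 21 methyl ketone tetrakis(silyl ether) (6R,10S,11S,14R,26R)
Conditions: PdCl2(MeCN)2 (5 mol%), acetone/H2O, 25 °C
Reagents that add atoms: water, O
Why: Mild Lewis-acid ketal cleavage unmasks the methyl ketone while the four silyl ethers stay, and the near-neutral medium avoids epimerisation at C14.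

Step 15
Reactants: 21 methyl ketone tetrakis(silyl ether) (6R,10S,11S,14R,26R)
Product: 22 alkenyl triflate tetrakis(silyl ether) (6R,10S,11S,14R,26R)
Conditions: KN(SiMe3)2, THF, −78 °C; then N-(5-chloropyridin-2-yl)bis(trifluoromethanesulfonyl)imide
Reagents that add atoms: Comins' reagent, O=S(=O)(N(c1ccc(Cl)cn1)S(=O)(=O)C(F)(F)F)C(F)(F)F
Why: Kinetic deprotonation by the bulky amide occurs at the methyl group and O-triflation of that enolate gives the 1,1-disubstituted alkenyl triflate (C15=CH2) without touching C14.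

Step 16
Reactants: 23 (2E)-3-(tributylstannyl)prop-2-en-1-ol
Product: 24 (2E)-3-(tributylstannyl)prop-2-enal
Conditions: MnO2, CH2Cl2, 25 °C
Reagents that add atoms: none
Why: MnO2 oxidises the allylic alcohol to the enal (allylic oxidation) with the E geometry and the tin group intact.

Step 17
Reactants: 25 methyl 2-[bis(2,2,2-trifluoroethoxy)phosphoryl]acetate; 26 5-bromo-2-methylpent-2-ene
Product: 27 methyl 2-[bis(2,2,2-trifluoroethoxy)phosphoryl]-6-methylhept-5-enoate
Conditions: NaH, NaI (cat.), DMF, 0 → 45 °C
Reagents that add atoms: none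
Why: The phosphonoacetate anion is C-alkylated by the primary bromide (SN2 enolate alkylation).

Step 18
Reactants: 24 (2E)-3-(tributylstannyl)prop-2-enal; 27 methyl 2-[bis(2,2,2-trifluoroethoxy)phosphoryl]-6-methylhept-5-enoate
Product: 28 methyl (2Z,4E)-2-(4-methylpent-3-en-1-yl)-5-(tributylstannyl)penta-2,4-dienoate
Conditions: KN(SiMe3)2, 18-crown-6, THF, −78 °C
Reagents that add atoms: none
Why: Still–Gennari olefination: the electron-poor bis(trifluoroethyl) phosphonate under dissociating conditions gives the kinetic Z enoate, with the ester (future C28) cis to the stannylvinyl arm, and the E stannyl alkene is carried over from 24.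

Step 19
Reactants: 28 methyl (2Z,4E)-2-(4-methylpent-3-en-1-yl)-5-(tributylstannyl)penta-2,4-dienoate
Product: 29 (2Z,4E)-2-(4-methylpent-3-en-1-yl)-5-(tributylstannyl)penta-2,4-dien-1-ol
Conditions: i-Bu2AlH, CH2Cl2, −78 °C
Reagents that add atoms: none
Why: The aluminium hydride reduces the ester to the allylic alcohol (1,2-reduction) at low temperature; the alkenylstannane and the alkenes are inert.

Step 20
Reactants: 29 (2Z,4E)-2-(4-methylpent-3-en-1-yl)-5-(tributylstannyl)penta-2,4-dien-1-ol
Product: 30 (2Z,4E)-2-(4-methylpent-3-en-1-yl)-5-(tributylstannyl)penta-2,4-dien-1-yl acetate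
Conditions: Ac2O, pyridine, DMAP (cat.), CH2Cl2, 0 °C
Reagents that add atoms: acetic anhydride, CC(=O)OC(C)=O
Why: Acylation of the primary allylic alcohol installs the acetate of the target before the fragments are joined.

Step 21
Reactants: 22 alkenyl triflate tetrakis(silyl ether) (6R,10S,11S,14R,26R); 30 (2Z,4E)-2-(4-methylpent-3-en-1-yl)-5-(tributylstannyl)penta-2,4-dien-1-yl acetate
Product: 31 silylated triene acetate (6R,10S,11S,14S,26R)
Conditions: Pd2(dba)3 (cat.), AsPh3, CuI (cat.), LiCl, NMP, 25 °C
Reagents that add atoms: none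
Why: Stille coupling of alkenyl triflate and alkenylstannane, both with retention, joins C15 to C16 and completes the triene; the copper and chloride additives let it run at room temperature, where zerovalent palladium does not ionise the allylic acetate.

Step 22
Reactants: 31 silylated triene acetate (6R,10S,11S,14S,26R)
Product: 32 tetraol acetate (6R,10S,11S,14S,26R)
Conditions: HF·pyridine, pyridine, THF, 0 → 25 °C
Reagents that add atoms: none
Why: Buffered fluoride cleaves all four silyl ethers (desilylation) and leaves the allylic acetate and the triene intact.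

Step 23
Reactants: 32 tetraol acetate (6R,10S,11S,14S,26R)
Product: 33 target spiro enal (2Z,6R,10S,11S,14S,16E,18Z,26R)
Conditions: MnO2, CH2Cl2, 25 °C
Reagents that add atoms: none
Why: MnO2 oxidises only the allylic C1 alcohol (chemoselective allylic oxidation) to the Z enal; the saturated primary, the secondary and the tertiary alcohol and the acetate are untouched.

**Compound list**

1 | dimethyl 3-oxohexanedioate | COC(=O)CC(=O)CCC(=O)OC | starting material
2 | dimethyl 2-methyl-3-oxohexanedioate (racemic, labile centre) | COC(=O)C(C)C(=O)CCC(=O)OC | intermediate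
3 | dimethyl (2Z)-2-methyl-3-(trifluoromethanesulfonyloxy)hex-2-enedioate | COC(=O)/C(C)=C(\OS(=O)(=O)C(F)(F)F)CCC(=O)OC | intermediate
4 | dimethyl (2Z)-3-ethenyl-2-methylhex-2-enedioate | COC(=O)/C(C)=C(\C=C)CCC(=O)OC | intermediate
5 | di-tert-butyl 2-diazopropanedioate | CC(C)(C)OC(=O)C(=[N+]=[N-])C(=O)OC(C)(C)C | starting material
6 | di-tert-butyl (2S)-2-[(2Z)-1,6-dimethoxy-2-methyl-1,6-dioxohex-2-en-3-yl]cyclopropane-1,1-dicarboxylate | CC(C)(C)OC(=O)C1(C(=O)OC(C)(C)C)C[C@H]1/C(CCC(=O)OC)=C(/C)C(=O)OC | intermediate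
7 | (4Z)-4-[(1S)-2,2-bis(tert-butoxycarbonyl)cyclopropyl]-6-methoxy-5-methyl-6-oxohex-4-enoic acid | CC(C)(C)OC(=O)C1(C(=O)OC(C)(C)C)C[C@H]1/C(CCC(=O)O)=C(/C)C(=O)OC | intermediate
8 | 1-(cyclopent-1-en-1-yl)pyrrolidine | C1CCN(C1)C1=CCCC1 | starting material
9 | acid chloride of 7 | CC(C)(C)OC(=O)C1(C(=O)OC(C)(C)C)C[C@H]1/C(CCC(Cl)=O)=C(/C)C(=O)OC | intermediate
10 | acyl enamine: 1-(2-acylcyclopent-1-en-1-yl)pyrrolidine carrying the acyl group of 7 | CC(C)(C)OC(=O)C1(C(=O)OC(C)(C)C)C[C@H]1/C(CCC(=O)C1=C(N2CCCC2)CCC1)=C(/C)C(=O)OC | intermediate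
11 | di-tert-butyl (2S)-2-[(2Z)-1-methoxy-2-methyl-1,6-dioxo-6-(2-oxocyclopentyl)hex-2-en-3-yl]cyclopropane-1,1-dicarboxylate (ring carbon between the carbonyls epimeric and enolised) | CC(C)(C)OC(=O)C1(C(=O)OC(C)(C)C)C[C@H]1/C(CCC(=O)C1CCCC1=O)=C(/C)C(=O)OC | intermediate
12 | spiro diketone malonate (6R,11S): spiro[4.5]decane with ketones at C26 (ring S) and C10 (ring B) on either side of spiro C11; C6 carries CH2CH(CO2tBu)2 cis to C26; C7 carries the exocyclic Z =C(CH3)CO2CH3 with the ester cis to C6 | C1CC[C@]2([C@H](CC(C(=O)OC(C)(C)C)C(=O)OC(C)(C)C)/C(=C(/C)C(=O)OC)CCC2=O)C1=O | intermediate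
13 | spiro diketone malonic acid (6R,11S): 12 with both tert-butyl esters cleaved | C1CC[C@]2([C@H](CC(C(=O)O)C(=O)O)/C(=C(/C)C(=O)OC)CCC2=O)C1=O | intermediate
14 | spiro diketone acid (6R,11S): as 12 with CH2CH2CO2H on C6 | C1CC[C@]2([C@H](CCC(=O)O)/C(=C(/C)C(=O)OC)CCC2=O)C1=O | intermediate
15 | hydroxy ketone acid (6R,10S,11R): 14 with C10 as C(CH3)(OH), hydroxyl cis to C26 and to the C6 arm | C1CC[C@]2([C@H](CCC(=O)O)/C(=C(/C)C(=O)OC)CC[C@]2(C)O)C1=O | intermediate
16 | silyl enol ether: C26 trimethylsilyl enol ether (C14=C26) of 15, also silylated at the C10 hydroxyl and the carboxyl group | C=1CC[C@]2([C@H](CCC(=O)O[Si](C)(C)C)/C(=C(/C)C(=O)OC)CC[C@]2(C)O[Si](C)(C)C)C=1O[Si](C)(C)C | intermediate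
17 | ketal hydroxy ketone acid (6R,10S,11R,14R): 15 with a 2-methyl-1,3-dioxolan-2-yl group on C14, on the ring S face cis to C6 | CC1(OCCO1)[C@@H]1CC[C@]2([C@H](CCC(=O)O)/C(=C(/C)C(=O)OC)CC[C@]2(C)O)C1=O | intermediate
18 | ketal diol acid (6R,10S,11S,14R,26R): 17 with C26 as CHOH, hydroxyl cis to the C14 substituent and to C6 | CC1(OCCO1)[C@@H]1CC[C@]2([C@H](CCC(=O)O)/C(=C(/C)C(=O)OC)CC[C@]2(C)O)[C@@H]1O | intermediate
19 | ketal tetraol (6R,10S,11S,14R,26R): 18 with C3 and C1 as CH2OH | CC1(OCCO1)[C@@H]1CC[C@]2([C@H](CCCO)/C(=C(/C)CO)CC[C@]2(C)O)[C@@H]1O | intermediate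
20 | ketal tetrakis(silyl ether) (6R,10S,11S,14R,26R): 19 with tert-butyldimethylsilyl ethers at the C1, C3, C10 and C26 oxygens | CC1(OCCO1)[C@@H]1CC[C@]2([C@H](CCCO[Si](C)(C)C(C)(C)C)/C(=C(/C)CO[Si](C)(C)C(C)(C)C)CC[C@]2(C)O[Si](C)(C)C(C)(C)C)[C@@H]1O[Si](C)(C)C(C)(C)C | intermediate
21 | methyl ketone tetrakis(silyl ether) (6R,10S,11S,14R,26R): 20 with acetyl on C14 | CC(=O)[C@@H]1CC[C@]2([C@H](CCCO[Si](C)(C)C(C)(C)C)/C(=C(/C)CO[Si](C)(C)C(C)(C)C)CC[C@]2(C)O[Si](C)(C)C(C)(C)C)[C@@H]1O[Si](C)(C)C(C)(C)C | intermediate
22 | alkenyl triflate tetrakis(silyl ether) (6R,10S,11S,14R,26R): 21 with C14 bearing C(OSO2CF3)=CH2 | C=C(OS(=O)(=O)C(F)(F)F)[C@@H]1CC[C@]2([C@H](CCCO[Si](C)(C)C(C)(C)C)/C(=C(/C)CO[Si](C)(C)C(C)(C)C)CC[C@]2(C)O[Si](C)(C)C(C)(C)C)[C@@H]1O[Si](C)(C)C(C)(C)C | intermediate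
23 | (2E)-3-(tributylstannyl)prop-2-en-1-ol | CCCC[Sn](CCCC)(CCCC)/C=C/CO | starting material
24 | (2E)-3-(tributylstannyl)prop-2-enal | CCCC[Sn](CCCC)(CCCC)/C=C/C=O | intermediate
25 | methyl 2-[bis(2,2,2-trifluoroethoxy)phosphoryl]acetate | COC(=O)CP(=O)(OCC(F)(F)F)OCC(F)(F)F | starting material
26 | 5-bromo-2-methylpent-2-ene | CC(C)=CCCBr | starting material
27 | methyl 2-[bis(2,2,2-trifluoroethoxy)phosphoryl]-6-methylhept-5-enoate | COC(=O)C(CCC=C(C)C)P(=O)(OCC(F)(F)F)OCC(F)(F)F | intermediate
28 | methyl (2Z,4E)-2-(4-methylpent-3-en-1-yl)-5-(tributylstannyl)penta-2,4-dienoate | CCCC[Sn](CCCC)(CCCC)/C=C/C=C(/CCC=C(C)C)C(=O)OC | intermediate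
29 | (2Z,4E)-2-(4-methylpent-3-en-1-yl)-5-(tributylstannyl)penta-2,4-dien-1-ol | CCCC[Sn](CCCC)(CCCC)/C=C/C=C(/CCC=C(C)C)CO | intermediate
30 | (2Z,4E)-2-(4-methylpent-3-en-1-yl)-5-(tributylstannyl)penta-2,4-dien-1-yl acetate | CCCC[Sn](CCCC)(CCCC)/C=C/C=C(/CCC=C(C)C)COC(C)=O | intermediate
31 | silylated triene acetate (6R,10S,11S,14S,26R): 32 with tert-butyldimethylsilyl ethers at the C1, C3, C10 and C26 oxygens | C=C(/C=C/C=C(/CCC=C(C)C)COC(C)=O)[C@@H]1CC[C@]2([C@H](CCCO[Si](C)(C)C(C)(C)C)/C(=C(/C)CO[Si](C)(C)C(C)(C)C)CC[C@]2(C)O[Si](C)(C)C(C)(C)C)[C@@H]1O[Si](C)(C)C(C)(C)C | intermediate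
32 | tetraol acetate (6R,10S,11S,14S,26R): the target with C1 as CH2OH | C=C(/C=C/C=C(/CCC=C(C)C)COC(C)=O)[C@@H]1CC[C@]2([C@H](CCCO)/C(=C(/C)CO)CC[C@]2(C)O)[C@@H]1O | intermediate
33 | target spiro enal (2Z,6R,10S,11S,14S,16E,18Z,26R), CNP0205332.1 | C=C(/C=C/C=C(/CCC=C(C)C)COC(C)=O)[C@@H]1CC[C@]2([C@H](CCCO)/C(=C(/C)C=O)CC[C@]2(C)O)[C@@H]1O | target

**Step count and risks**

Total step count: 23. Longest linear sequence: 18 steps (steps 1 to 15 and 21 to 23).

Steps most likely to fail:

Step 7. The hindered enolate carbon may open the cyclopropane too slowly, or alkylation may take place on the acyl oxygen instead of on C11. The fallback sets out from 11 and runs the ring opening on oxygen on purpose (Cs2CO3, DMSO, 40 °C; the free enolate oxygen attacks C6 in a 6-exo-tet opening with inversion). This gives the cyclic enol ether di-tert-butyl 2-{[(2R,3Z,6E)-3-(1-methoxy-1-oxopropan-2-ylidene)-6-(2-oxocyclopentylidene)oxan-2-yl]methyl}propanedioate F1. Pd(PPh3)4 in THF at 50 °C then ionises the allylic C6–O bond anti to oxygen, and the liberated diketonate returns on carbon anti to the metal (the known palladium-catalysed O-to-C allyl transfer of enol ethers of 1,3-diketones). C6 keeps the configuration of F1 and the route is rejoined at 12.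

Step 4. Enantioselection or conversion may be poor because the terminal alkene belongs to an electron-poor diene and the diazo ester is bulky. The fallback sets out from 4 and 5 and gives up asymmetric catalysis: Rh2(esp)2 gives the racemic cyclopropane tetraester F2, LiOH gives the racemic acid F3, and crystallisation with the appropriate 1-phenylethan-1-amine enantiomer gives the salt of the S acid, 1-phenylethan-1-aminium (4Z)-4-[(1S)-2,2-bis(tert-butoxycarbonyl)cyclopropyl]-6-methoxy-5-methyl-6-oxohex-4-enoate F4. Acidification returns to the route at 7.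

Step 9. The organometallic may add to the five-ring ketone, show poor facial selectivity, or cleave the 1,3-diketone by retro-Claisen fragmentation. The fallback sets out from 14 and replaces carbonyl addition by olefination and hydration. The non-basic Zn/CH2Br2/TiCl4 reagent methylenates the more reactive six-ring ketone to the exocyclic alkene keto acid F5 (6R,11R). Oxymercuration (Hg(OAc)2, THF/H2O) should place mercury on the open equatorial face and let water enter axially, giving the organomercurial F6 with axial hydroxyl and equatorial CH2HgOAc on C10. Demercuration (NaBH4, aq. NaOH, 0 °C, short contact) comes back to the route at 15.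

Further compounds
F1 | step 7 | di-tert-butyl 2-{[(2R,3Z,6E)-3-(1-methoxy-1-oxopropan-2-ylidene)-6-(2-oxocyclopentylidene)oxan-2-yl]methyl}propanedioate | CC(C)(C)OC(=O)C(C[C@H]1O/C(CC/C1=C(\C)C(=O)OC)=C1\CCCC1=O)C(=O)OC(C)(C)C
F2 | step 4 | racemic di-tert-butyl 2-[(2Z)-1,6-dimethoxy-2-methyl-1,6-dioxohex-2-en-3-yl]cyclopropane-1,1-dicarboxylate | CC(C)(C)OC(=O)C1(C(=O)OC(C)(C)C)CC1/C(CCC(=O)OC)=C(/C)C(=O)OC
F3 | step 4 | racemic (4Z)-4-[2,2-bis(tert-butoxycarbonyl)cyclopropyl]-6-methoxy-5-methyl-6-oxohex-4-enoic acid | CC(C)(C)OC(=O)C1(C(=O)OC(C)(C)C)CC1/C(CCC(=O)O)=C(/C)C(=O)OC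
F4 | step 4 | 1-phenylethan-1-aminium (4Z)-4-[(1S)-2,2-bis(tert-butoxycarbonyl)cyclopropyl]-6-methoxy-5-methyl-6-oxohex-4-enoate (one enantiomer of the amine, drawn without its configuration) | CC(C)(C)OC(=O)C1(C(=O)OC(C)(C)C)C[C@H]1/C(CCC(=O)[O-])=C(/C)C(=O)OC.CC([NH3+])c1ccccc1
F5 | step 9 | exocyclic alkene keto acid (6R,11R): 14 with C10=CH2 in place of the C10 ketone | C1CC[C@]2([C@H](CCC(=O)O)/C(=C(/C)C(=O)OC)CCC2=C)C1=O
F6 | step 9 | organomercurial: 15 with CH2HgOAc in place of the C10 methyl | C1CC[C@]2([C@H](CCC(=O)O)/C(=C(/C)C(=O)OC)CC[C@]2(C[Hg]OC(C)=O)O)C1=O
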